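**Strategy.** Everything rests on reading ring A as a homoaldol: the oxygen on C2 is γ to C9 across the quaternary C10, and C9, an alkene carbon of ring B in the target, can be a ketone. C1 is therefore brought in as the methylene of a siloxycyclopropane fused to C9–C10 of a carvone-derived ring B that carries a C2 aldehyde on its C5 side chain. In the key step a Lewis acid lets this cyclopropane attack the aldehyde: the C1–C9 bond breaks, the C1–C2 bond forms, ring A closes as a trans-decalin with the 2α-hydroxyl, and the C9 ketone returns as the handle for the C8=C9 alkene and side chain.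

Key step: step 7

Remark on the chemistry: labdane numbering of the target (C1–C20; C20 is the methyl on C10) and its α/β descriptors are used for every intermediate. "Bicyclic core" means the trans-decalin C1–C10 with the C4 gem-dimethyl, the C8 methyl and the 10β-methyl (5α-H), without the C11–C16 chain. The minor C8 epimer formed in step 1 converges in step 8, where C8 becomes sp2.

Step 1
Reactants: 1 (R)-(−)-carvone
Product: 2 trans-6-methylcarvone
Conditions: LDA, THF, −78 °C; MeI, −78 to −20 °C
Reagents that add atoms: iodomethane CI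
Why: Kinetic α′-enolate alkylation, in which iodomethane enters anti to the neighbouring isopropenyl group to give the trans isomer and so places the future C8 methyl.

Step 2
Reactants: 2 trans-6-methylcarvone
Product: 4 ring B acetoxy enone, via methoxy hydroperoxide 3 (not isolated)
Conditions: O3, CH2Cl2/MeOH, −78 °C (Sudan red end point); then Ac2O, Et3N, DMAP, 0 °C to rt
Reagents that add atoms: ozone [O-][O+]=O; methanol CO
Why: Chemoselective ozonolysis of the electron-rich isopropenyl group followed by Criegee rearrangement of the acetylated methoxy hydroperoxide should give the C7 acetate with retention (7α), the ester carbonyl oxygen coming from methanol.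

Step 3
Reactants: 4 ring B acetoxy enone; 5 prenyltrimethylsilane
Product: 6 ring B silyl enol ether
Conditions: Me3SiNTf2 (5 mol%), 2,6-di-tert-butylpyridine (10 mol%), CH2Cl2, −78 to −40 °C; Et3N quench
Reagents that add atoms: none
Why: Silyl-cation-catalysed Hosomi–Sakurai conjugate addition with silyl transfer, in which the allylsilane attacks through its γ-carbon to create the quaternary C4, adds anti to the 7α-acetoxy group to set C5 (5α-H) and leaves the enolate trapped regiospecifically as the C9=C10 trimethylsilyl enol ether.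

Step 4
Reactants: 6 ring B silyl enol ether
Product: 7 vinyl siloxycyclopropane
Conditions: Et2Zn, CH2I2, CH2Cl2, 0 °C
Reagents that add atoms: diiodomethane ICI
Why: Furukawa–Simmons–Smith cyclopropanation, which should be chemoselective for the electron-rich enol ether and deliver the C1 methylene to the α face, anti to the pseudoaxial C5 substituent and the 8β-methyl, thereby fixing C10 (C20 β, C1 α).

Step 5
Reactants: 7 vinyl siloxycyclopropane
Product: 9 primary alcohol, via alkylborane 8 (not isolated)
Conditions: 9-BBN, THF, 0 °C to rt; then 30% H2O2, aq. NaOAc, 0 °C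
Reagents that add atoms: hydrogen peroxide OO
Why: Anti-Markovnikov hydroboration–oxidation of the only remaining alkene puts the oxygen on C2, the acetate buffer being chosen to spare the silyl cyclopropyl ether and the C7 acetate.

Step 6
Reactants: 9 primary alcohol
Product: 10 siloxycyclopropane aldehyde
Conditions: Dess–Martin periodinane, pyridine, CH2Cl2, 0 °C
Reagents that add atoms: none
Why: Dess–Martin oxidation under buffered, non-acidic conditions gives the C2 aldehyde without opening the siloxycyclopropane.

Step 7
Reactants: 10 siloxycyclopropane aldehyde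
Product: 11 decalin hydroxy ketone
Conditions: TiCl4 (1.1 equiv), CH2Cl2, −78 °C; aq. NaHCO3
Reagents that add atoms: none
Why: Proposed new method: TiCl4 activates the C2 aldehyde and the strained C1–C9 σ-bond of the siloxycyclopropane, polarised by the oxygen on C9, attacks it through C1 (a homo-Mukaiyama aldol; a β-titanio ketone formed by prior ring opening would give the same product), after which the C9 silyloxycarbenium ion loses Me3SiCl to give the ketone. The closest known reaction types are the titanium homoenolate addition to aldehydes from 1-alkoxy-1-siloxycyclopropanes (Nakamura–Kuwajima homoaldol) and the electrophilic opening of ketone-derived siloxycyclopropanes at the CH2 carbon by protons, halogens or metal salts; the intramolecular carbonyl addition of a ketone homoenolate equivalent is the untested part. Ring A closes in a 6-exo-trig mode onto the aldehyde, and its trans fusion is already fixed by C5 and C10. The new stereocentre C2 is controlled by the chair-like transition state, in which the titanium-bound oxygen must lie equatorial because an axial one would be syn-diaxial to both C20 and the 4β-methyl, which gives the 2α-alcohol. The step needs cleavage of C1–C9 rather than C9–C10 and C–C bond formation rather than protodesilylation; the donor oxygen on C9 (only C1–C9 cleavage gives an oxygen-stabilised cation), the quaternary C10, the gem-dimethyl effect of C4 and strictly anhydrous conditions should secure this.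

Step 8
Reactants: 11 decalin hydroxy ketone
Product: 13 decalin enone, via diacetate 12 (not isolated)
Conditions: Ac2O, Et3N, DMAP, CH2Cl2, rt; then DBU, 40 °C
Reagents that add atoms: acetic anhydride CC(=O)OC(C)=O
Why: Acetylation of the unhindered equatorial 2α-hydroxyl followed by E1cB elimination of the β-acetoxy ketone gives the C7=C8 enone, removes the temporary C7 and C8 centres and also converges any enone already formed in step 7.

Step 9
Reactants: 13 decalin enone
Product: 14 dienyl triflate
Conditions: Tf2O, 2,6-di-tert-butyl-4-methylpyridine, CH2Cl2, 0 °C to rt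
Reagents that add atoms: trifluoromethanesulfonic anhydride O=S(=O)(OS(=O)(=O)C(F)(F)F)C(F)(F)F
Why: O-triflation of the enone and γ-deprotonation (dienyl triflate formation) can only take the C6 proton because C10 is quaternary, which gives the C6=C7/C8=C9 diene with the triflate on C9 under conditions that spare the acetate.

Step 10
Reactants: 14 dienyl triflate
Product: 15 epoxy triflate
Conditions: mCPBA, NaHCO3, CH2Cl2, 0 °C
Reagents that add atoms: meta-chloroperbenzoic acid OOC(=O)c1cccc(Cl)c1
Why: Prilezhaev epoxidation should take the C6=C7 bond, the only alkene not deactivated by the triflate, from the α face because the β face is shielded by the axial C20 and 4β-methyl groups.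

Step 11
Reactants: 15 epoxy triflate
Product: 16 6-keto triflate
Conditions: BF3·OEt2 (20 mol%), CH2Cl2, −40 °C
Reagents that add atoms: none
Why: Meinwald rearrangement, in which the epoxide ionises at the allylic C7 and the 6β-hydride shifts to C7, should give the C6 ketone without touching C5.

Step 12
Reactants: 16 6-keto triflate
Product: 17 7α-hydroxy-6-keto triflate
Conditions: NaHMDS (1.05 equiv), THF, −78 °C; 2-(benzenesulfonyl)-3-phenyloxaziridine; aq. NH4Cl at −78 °C
Reagents that add atoms: 2-(benzenesulfonyl)-3-phenyloxaziridine O=S(=O)(c1ccccc1)N1OC1c1ccccc1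
Why: Davis α-hydroxylation of the sodium enolate formed at the doubly activated (α-keto and allylic) C7, with axial attack from the less hindered α face setting the 7α-hydroxyl, while the amide base is too weak to enolise the acetate.

Step 13
Reactants: 17 7α-hydroxy-6-keto triflate
Product: 18 6β,7α-diol triflate
Conditions: NaBH4, MeOH/THF, −20 °C
Reagents that add atoms: none
Why: Borohydride reduction in which hydride can only approach C6 from the α face, the β face being blocked by C20 and the 4β-methyl, which gives the axial 6β-alcohol.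

Step 14
Reactants: 18 6β,7α-diol triflate
Product: 19 triacetoxy triflate
Conditions: Ac2O, DMAP, pyridine, 50 °C
Reagents that add atoms: acetic anhydride CC(=O)OC(C)=O
Why: DMAP-catalysed acetylation under forcing conditions should esterify both the allylic 7α- and the hindered axial 6β-hydroxyl.

Step 15
Reactants: 20 (E)-3-methylpent-2-en-4-yn-1-ol
Product: 21 (E)-3-methylpenta-2,4-dien-1-ol
Conditions: H2 (1 atm), Pd/CaCO3 poisoned with Pb(OAc)2, quinoline, EtOAc, rt
Reagents that add atoms: none
Why: Lindlar semi-hydrogenation reduces the terminal alkyne to the vinyl group and leaves the (E)-trisubstituted alkene unchanged.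

Step 16
Reactants: 19 triacetoxy triflate; 21 (E)-3-methylpenta-2,4-dien-1-ol
Product: 23 target triacetate, via bis-boryl intermediate 22 (not isolated)
Conditions: 21, 9-BBN (2.2 equiv), THF, 0 °C to rt; then 19, PdCl2(dppf), AsPh3, aq. K3PO4, DMF, 50 °C
Reagents that add atoms: none
Why: The first equivalent of 9-BBN masks the hydroxyl as a borinate and the second hydroborates the terminal vinyl group at C11, after which a B-alkyl Suzuki–Miyaura coupling with the C9 triflate should form the C9–C11 bond with retention of both alkene geometries and release the C15 alcohol on work-up.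

**Compound list**

1 | (R)-(−)-carvone, (5R)-2-methyl-5-(prop-1-en-2-yl)cyclohex-2-en-1-one | CC1=CC[C@@H](C(C)=C)CC1=O | starting material
2 | trans-6-methylcarvone, (5R,6S)-2,6-dimethyl-5-(prop-1-en-2-yl)cyclohex-2-en-1-one | CC1=CC[C@@H](C(C)=C)[C@H](C)C1=O | intermediate
3 | (5R,6S)-5-(1-hydroperoxy-1-methoxyethyl)-2,6-dimethylcyclohex-2-en-1-one (both epimers at the peroxy carbon) | CC1=CC[C@@H](C(C)(OC)OO)[C@H](C)C1=O | intermediate
4 | (1R,6S)-4,6-dimethyl-5-oxocyclohex-3-en-1-yl acetate (ring B enone: C9 ketone, C10=C5, 7α-acetoxy, 8β-methyl) | CC1=CC[C@@H](OC(C)=O)[C@H](C)C1=O | intermediate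
5 | trimethyl(3-methylbut-2-en-1-yl)silane (prenyltrimethylsilane) | CC(C)=CC[Si](C)(C)C | starting material
6 | ring B silyl enol ether: C9(OSiMe3)=C10(CH3), 7α-acetoxy, 8β-methyl, β-(2-methylbut-3-en-2-yl) group on C5 (5α-H) | C=CC(C)(C)[C@@H]1C[C@@H](OC(C)=O)[C@H](C)C(O[Si](C)(C)C)=C1C | intermediate
7 | siloxycyclopropane: bicyclo[4.1.0]heptane in which the C1 methylene bridges C9 and C10 on the α face; 9β-OSiMe3, 10β-methyl, 8β-methyl, 7α-acetoxy, β-(2-methylbut-3-en-2-yl) on C5 | C=CC(C)(C)[C@@H]1C[C@@H](OC(C)=O)[C@H](C)[C@@]2(O[Si](C)(C)C)C[C@@]12C | intermediate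
8 | B-alkyl-9-BBN adduct of 7 (9-borabicyclo[3.3.1]nonan-9-yl on C2) | B1(CCC(C)(C)[C@@H]2C[C@@H](OC(C)=O)[C@H](C)[C@@]3(O[Si](C)(C)C)C[C@@]23C)C2CCCC1CCC2 | intermediate
9 | primary alcohol: as 7, with a 4-hydroxy-2-methylbutan-2-yl group on C5 (hydroxyl on C2) | OCCC(C)(C)[C@@H]1C[C@@H](OC(C)=O)[C@H](C)[C@@]2(O[Si](C)(C)C)C[C@@]12C | intermediate
10 | aldehyde: as 7, with a 2-methyl-4-oxobutan-2-yl group on C5 (C2 aldehyde) | O=CCC(C)(C)[C@@H]1C[C@@H](OC(C)=O)[C@H](C)[C@@]2(O[Si](C)(C)C)C[C@@]12C | intermediate
11 | 7α-acetoxy-2α-hydroxy-8β-methyl-9-oxo bicyclic core | O[C@H]1CC(C)(C)[C@@H]2C[C@@H](OC(C)=O)[C@H](C)C(=O)[C@@]2(C)C1 | intermediate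
12 | 2α,7α-diacetoxy-8β-methyl-9-oxo bicyclic core | CC(=O)O[C@H]1CC(C)(C)[C@@H]2C[C@@H](OC(C)=O)[C@H](C)C(=O)[C@@]2(C)C1 | intermediate
13 | 2α-acetoxy-9-oxo bicyclic core with the C7=C8 double bond (enone) | CC(=O)O[C@H]1CC(C)(C)[C@@H]2CC=C(C)C(=O)[C@@]2(C)C1 | intermediate
14 | 2α-acetoxy bicyclic core with C6=C7 and C8=C9 double bonds and a triflate on C9 | CC(=O)O[C@H]1CC(C)(C)[C@@H]2C=CC(C)=C(OS(=O)(=O)C(F)(F)F)[C@@]2(C)C1 | intermediate
15 | 6α,7α-epoxide of 14 | CC(=O)O[C@H]1CC(C)(C)[C@@H]2[C@H]3O[C@H]3C(C)=C(OS(=O)(=O)C(F)(F)F)[C@@]2(C)C1 | intermediate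
16 | 2α-acetoxy-6-oxo bicyclic core with the C8=C9 double bond and a triflate on C9 | CC(=O)O[C@H]1CC(C)(C)[C@@H]2C(=O)CC(C)=C(OS(=O)(=O)C(F)(F)F)[C@@]2(C)C1 | intermediate
17 | 7α-hydroxy derivative of 16 | CC(=O)O[C@H]1CC(C)(C)[C@@H]2C(=O)[C@@H](O)C(C)=C(OS(=O)(=O)C(F)(F)F)[C@@]2(C)C1 | intermediate
18 | 2α-acetoxy-6β,7α-dihydroxy bicyclic core with the C8=C9 double bond and a triflate on C9 | CC(=O)O[C@H]1CC(C)(C)[C@@H]2[C@H](O)[C@@H](O)C(C)=C(OS(=O)(=O)C(F)(F)F)[C@@]2(C)C1 | intermediate
19 | 2α,6β,7α-triacetoxy bicyclic core with the C8=C9 double bond and a triflate on C9 | CC(=O)O[C@H]1CC(C)(C)[C@@H]2[C@H](OC(C)=O)[C@@H](OC(C)=O)C(C)=C(OS(=O)(=O)C(F)(F)F)[C@@]2(C)C1 | intermediate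
20 | (E)-3-methylpent-2-en-4-yn-1-ol | C#C/C(C)=C/CO | starting material
21 | (E)-3-methylpenta-2,4-dien-1-ol | C=C/C(C)=C/CO | intermediate
22 | (E)-5-(9-borabicyclo[3.3.1]nonan-9-yl)-3-methylpent-2-en-1-yl 9-borabicyclo[3.3.1]nonan-9-yl ether (C-boryl at C11, O-boryl at O15) | B1(CC/C(C)=C/COB2C3CCCC2CCC3)C2CCCC1CCC2 | intermediate
23 | 2α,6β,7α-triacetoxylabda-8,13E-dien-15-ol (CNP0305346.2) | CC(=O)O[C@H]1CC(C)(C)[C@@H]2[C@H](OC(C)=O)[C@@H](OC(C)=O)C(C)=C(CC/C(C)=C/CO)[C@@]2(C)C1 | target

**Step count and risks**

Total step count: 16. Longest linear sequence: 15 (steps 1–14 and 16, from (R)-carvone).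

Step 7 (Proposed new method). What may go wrong: the Lewis acid opens the cyclopropane by protodesilylation or chloride capture before the C1–C2 bond forms, or the aldehyde is consumed by oligomerisation. The fallback uses known chemistry and sets out from 10. N-Iodosuccinimide in CH2Cl2 at 0 °C opens the silyl cyclopropyl ether at C1 to the β-iodo ketone aldehyde F1. CrCl2 with catalytic cobalt phthalocyanine (C32H16CoN8) in DMF then turns the neopentyl-type iodide into an alkylchromium species that adds to the aldehyde but not to the ketone (Takai-type alkylchromium addition). This closes the C1–C2 bond and comes back to the route at 11.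

Step 11. What may go wrong: ionisation at the wrong epoxide carbon, migration of C5 instead of hydride (ring contraction), or proton loss to a dienol. The fallback sets out from 15. MgBr2·OEt2 in ether opens the epoxide at the allylic C7 with inversion to the bromohydrin F2. Dess–Martin oxidation gives the α-bromo ketone F3, and zinc in acetic acid removes the bromine, coming back to the route at 16.

Step 16. What may go wrong: slow transmetallation at the tetrasubstituted palladium-bound C9, flanked by the quaternary C10, so that acetate hydrolysis, reduction of the triflate or ionisation of the allylic C7 acetate takes over. The fallback sets out from 21 and 19. Silylation of 21 (TBSCl, imidazole) gives the silyl ether F4. 9-BBN gives the alkylborane F5, which iodine and NaOMe convert to the homoallylic iodide F6. Zinc dust with LiCl in THF gives the alkylzinc iodide F7, which is coupled with 19 in a base-free Negishi reaction (Pd(OAc)2, SPhos, THF/NMP) to the silyl ether F8 of the target. HF·pyridine removes the silyl group and comes back to the route at 23.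

**Further compounds**

F1 | step 7 | β-iodo ketone aldehyde: ring B 9-ketone with 10α-iodomethyl (C1), 10β-methyl, 8β-methyl, 7α-acetoxy and the 2-methyl-4-oxobutan-2-yl group on C5 | O=CCC(C)(C)[C@@H]1C[C@@H](OC(C)=O)[C@H](C)C(=O)[C@@]1(C)CI
F2 | step 11 | bromohydrin: 7β-bromo-6α-hydroxy derivative of the 2α-acetoxy C9 triflate | CC(=O)O[C@H]1CC(C)(C)[C@@H]2[C@@H](O)[C@H](Br)C(C)=C(OS(=O)(=O)C(F)(F)F)[C@@]2(C)C1
F3 | step 11 | α-bromo ketone: 7β-bromo-6-oxo derivative of the 2α-acetoxy C9 triflate | CC(=O)O[C@H]1CC(C)(C)[C@@H]2C(=O)[C@H](Br)C(C)=C(OS(=O)(=O)C(F)(F)F)[C@@]2(C)C1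
F4 | step 16 | tert-butyldimethylsilyl ether of 21 | C=C/C(C)=C/CO[Si](C)(C)C(C)(C)C
F5 | step 16 | B-alkyl-9-BBN adduct of F4 | B1(CC/C(C)=C/CO[Si](C)(C)C(C)(C)C)C2CCCC1CCC2
F6 | step 16 | (E)-tert-butyl[(5-iodo-3-methylpent-2-en-1-yl)oxy]dimethylsilane | ICC/C(C)=C/CO[Si](C)(C)C(C)(C)C
F7 | step 16 | alkylzinc iodide from F6 | I[Zn]CC/C(C)=C/CO[Si](C)(C)C(C)(C)C
F8 | step 16 | 15-O-tert-butyldimethylsilyl ether of 23 | CC(=O)O[C@H]1CC(C)(C)[C@@H]2[C@H](OC(C)=O)[C@@H](OC(C)=O)C(C)=C(CC/C(C)=C/CO[Si](C)(C)C(C)(C)C)[C@@]2(C)C1
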